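Ring C of the target (O1, the dimethyl-bearing C2, C3 and the C4 carbonyl) is treated as an isovaleryl side chain of ring B whose tertiary β-carbon has been oxidised and tied to the C8a oxygen, so only O1–C2 is disconnected. One aerobic palladium-catalysed operation desaturates that chain to the 3-methylbut-2-enoyl ketone and lets the C8a phenol close the pyranone. C2 becomes quaternary, which stops oxidation short of a chromone. The precursor is a methylene-bridged pair of hexasubstituted ortho-hydroxyaryl ketones, isobutyryl on ring A and isovaleryl on ring B. Its other four oxygens are methyl ethers, and it is assembled by a directed ortho-quinone methide cross-coupling.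

Key step: step 6

Remarks on the chemistry
- The target is achiral, so no stereocentre has to be set or preserved. Rings B and C carry chromanone numbering (O1, C2, C3, C4, C4a, C5 to C8, C8a). Ring A is the arene that bears the isobutyryl group.
- Assumption: 4-hydroxy-2,6-dimethoxybenzaldehyde, the two acid chlorides and aqueous formaldehyde are bought.
- The common phenol is made by deoxygenating a commercial para-hydroxybenzaldehyde. A peracid entry from 3,5-dimethoxy-4-methylbenzaldehyde is avoided. Its oxygen donors sit only meta to the formyl carbon, so hydride migration to the benzoic acid would compete with aryl migration.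
- The two halves differ by a single CH2, so statistical acylation or statistical bridging would give near-inseparable homologues. Each ketone is therefore made separately. The bridge is formed only when each partner has one open ring position left, which also excludes oligomers.

Step 1
Reactants: 1 4-hydroxy-2,6-dimethoxybenzaldehyde
Product: 3 3,5-dimethoxy-4-methylphenol, via benzylic alcohol 2 (not isolated)
Conditions: H2 (3 bar), 10% Pd/C, AcOH, 40 °C
Reagents that add atoms: none
Why: Catalytic hydrogenation of the aldehyde to alcohol 2 is followed in the same flask by benzylic hydrogenolysis, which is fast here because the para hydroxy group and the two ortho methoxy groups strongly stabilise positive charge at the benzylic carbon.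

Step 2
Reactants: 3 3,5-dimethoxy-4-methylphenol; 4 isobutyryl chloride
Product: 5 1-(6-hydroxy-2,4-dimethoxy-3-methylphenyl)-2-methylpropan-1-one (ring A ketone)
Conditions: iPrCOCl (1.05 equiv), BF3·OEt2, 0 → 70 °C; then H2O
Reagents that add atoms: isobutyryl chloride 4, CC(C)C(Cl)=O
Why: Friedel–Crafts acylation of a strongly activated phenol whose para position is blocked by the methyl group and whose two open positions are equivalent, so only one ortho-hydroxy ketone can form, the new acyl group shuts down a second acylation, and BF3 leaves aryl methyl ethers alone.

Step 3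
Reactants: 3 3,5-dimethoxy-4-methylphenol; 6 isovaleryl chloride
Product: 7 1-(6-hydroxy-2,4-dimethoxy-3-methylphenyl)-3-methylbutan-1-one (ring B ketone)
Conditions: iBuCOCl (1.05 equiv), BF3·OEt2, 0 → 70 °C; then H2O
Reagents that add atoms: isovaleryl chloride 6, CC(C)CC(Cl)=O
Why: The same Friedel–Crafts acylation with the homologous acid chloride, again with a single possible regiochemical outcome, places the free phenol (future O1) on one flank of the ketone and a methoxy group (future C5 oxygen) on the other.

Step 4
Reactants: 5 ring A ketone; 8 formaldehyde
Product: 9 1-[3-(dimethylaminomethyl)-2-hydroxy-4,6-dimethoxy-5-methylphenyl]-2-methylpropan-1-one (ring A Mannich base)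
Conditions: 37% aq. HCHO (3 equiv), 40% aq. Me2NH (3 equiv), EtOH, rt → 40 °C
Reagents that add atoms: formaldehyde 8, C=O; dimethylamine, CNC
Why: Phenolic Mannich reaction at the last aromatic C–H, which is ortho to the phenol and ortho and para to the methoxy groups, while the hindered tertiary α-carbon of the isobutyryl group is a poor competitor, which is why ring A and not ring B is made the electrophilic partner.

Step 5
Reactants: 9 ring A Mannich base; 7 ring B ketone
Product: 12 1-[2-hydroxy-3-[[2-hydroxy-4,6-dimethoxy-5-methyl-3-(3-methylbutanoyl)phenyl]methyl]-4,6-dimethoxy-5-methylphenyl]-2-methylpropan-1-one (bis(ortho-hydroxyaryl ketone) precursor), via ammonium iodide 10 (not isolated), via ortho-quinone methide 11 (not isolated)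
Conditions: MeI, MeCN, rt, then evaporate; 7 (1.3 equiv), K2CO3, MeCN, 50 °C
Reagents that add atoms: none
Why: N-Methylation turns the amine into a trimethylammonium leaving group, mild base then releases ortho-quinone methide 11 (the electrophile of base-catalysed phenol–formaldehyde condensation), and the phenolate of 7 adds through its single free ring carbon in a conjugate, Friedel–Crafts-type C-alkylation; neither partner has a second open position and no free formaldehyde is present, so homodimers and oligomers are excluded by design.

Step 6
Reactants: 12 bis(ortho-hydroxyaryl ketone) precursor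
Product: 14 8-[[2-hydroxy-4,6-dimethoxy-5-methyl-3-(2-methylpropanoyl)phenyl]methyl]-5,7-dimethoxy-2,2,6-trimethylchroman-4-one (tetramethyl ether of the target), via enone 13 (not isolated)
Conditions: Pd(OCOCF3)2 (15 mol %), 4,5-diazafluoren-9-one (15 mol %), DMSO, O2 (1 atm), 90 °C; then cat. NaOAc, 60 °C
Reagents that add atoms: none
Why: Proposed new method: carboxylate-assisted deprotonation of the ring B α-CH2 (future C3) should give a divalent palladium enolate, transfer of the tertiary hydrogen on the future C2 to the metal (β-hydride elimination) releases enone 13, and dioxygen reoxidises the zerovalent palladium left after loss of CF3CO2H, with water as the only by-product. The closest known reaction type is the aerobic Pd(OCOCF3)2/DMSO α,β-dehydrogenation of ketones (the diazafluorenone-ligated form handles acyclic ketones) and its tandem use on 2'-hydroxydihydrochalcones to give flavanones; the untested element is a purely aliphatic chain whose β-hydrogen is tertiary and not benzylic. Ring C then closes by 6-endo-trig oxa-Michael addition of the C8a phenol to the β,β-dimethyl enone, the closure on which classical 2,2-dimethylchroman-4-one syntheses rely, favoured by the gem-dimethyl effect and by relief of the twist in a doubly ortho-substituted aryl enone. No stereocentre is created, and because C2 ends quaternary the product offers no β-hydrogen for a second dehydrogenation, so a chromone cannot form. Site selectivity between the two ketones is needed and rests on the α-carbons: the isovaleryl CH2 can carry palladium, whereas the isobutyryl methine would require a crowded tertiary palladium enolate beside a doubly ortho-substituted arene. Selectivity between the two oxygens that flank the ring B ketone is secured by the C5 methyl ether, and both arenes are hexasubstituted, so aromatic C–H palladation has no site.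

Step 7
Reactants: 14 tetramethyl ether of the target
Product: 15 5,7-dihydroxy-2,2,6-trimethyl-8-[[2,4,6-trihydroxy-3-methyl-5-(2-methylpropanoyl)phenyl]methyl]chroman-4-one (CNP0186856.0)
Conditions: BBr3 (10 equiv), CH2Cl2, −78 → 0 °C; then ice-water
Reagents that add atoms: none
Why: Lewis-acid aryl methyl ether cleavage with BBr3, in which the two methoxy groups next to a ketone (C5 on ring B and the one ortho to the isobutyryl group on ring A) fall first through boron chelates and the two doubly flanked, out-of-plane methoxy groups are basic enough to follow at or below 0 °C, a temperature chosen to spare the diarylmethane link and the tertiary O1–C2 bond.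

Compound list
1 | 4-hydroxy-2,6-dimethoxybenzaldehyde | COc1cc(O)cc(OC)c1C=O | starting material
2 | 4-(hydroxymethyl)-3,5-dimethoxyphenol (not isolated) | COc1cc(O)cc(OC)c1CO | intermediate
3 | 3,5-dimethoxy-4-methylphenol | COc1cc(O)cc(OC)c1C | intermediate
4 | isobutyryl chloride | CC(C)C(Cl)=O | starting material
5 | 1-(6-hydroxy-2,4-dimethoxy-3-methylphenyl)-2-methylpropan-1-one | COc1cc(O)c(C(=O)C(C)C)c(OC)c1C | intermediate
6 | isovaleryl chloride | CC(C)CC(Cl)=O | starting material
7 | 1-(6-hydroxy-2,4-dimethoxy-3-methylphenyl)-3-methylbutan-1-one | COc1cc(O)c(C(=O)CC(C)C)c(OC)c1C | intermediate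
8 | formaldehyde | C=O | starting material
9 | 1-[3-(dimethylaminomethyl)-2-hydroxy-4,6-dimethoxy-5-methylphenyl]-2-methylpropan-1-one | COc1c(C)c(OC)c(CN(C)C)c(O)c1C(=O)C(C)C | intermediate
10 | [2-hydroxy-4,6-dimethoxy-5-methyl-3-(2-methylpropanoyl)phenyl]methyl-trimethylammonium iodide (not isolated) | COc1c(C)c(OC)c(C[N+](C)(C)C)c(O)c1C(=O)C(C)C.[I-] | intermediate
11 | 3,5-dimethoxy-4-methyl-6-methylidene-2-(2-methylpropanoyl)cyclohexa-2,4-dien-1-one (ortho-quinone methide, not isolated) | C=C1C(=O)C(C(=O)C(C)C)=C(OC)C(C)=C1OC | intermediate
12 | bis(ortho-hydroxyaryl ketone) precursor: ring A isobutyryl, ring B isovaleryl, four methyl ethers | COc1c(C(=O)C(C)C)c(O)c(Cc2c(O)c(C(=O)CC(C)C)c(OC)c(C)c2OC)c(OC)c1C | intermediate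
13 | ring B 3-methylbut-2-enoyl ketone (enone, not isolated) | COc1c(C(=O)C(C)C)c(O)c(Cc2c(O)c(C(=O)C=C(C)C)c(OC)c(C)c2OC)c(OC)c1C | intermediate
14 | 8-[[2-hydroxy-4,6-dimethoxy-5-methyl-3-(2-methylpropanoyl)phenyl]methyl]-5,7-dimethoxy-2,2,6-trimethylchroman-4-one | COc1c(C(=O)C(C)C)c(O)c(Cc2c3OC(C)(C)CC(=O)c3c(OC)c(C)c2OC)c(OC)c1C | intermediate
15 | 5,7-dihydroxy-2,2,6-trimethyl-8-[[2,4,6-trihydroxy-3-methyl-5-(2-methylpropanoyl)phenyl]methyl]chroman-4-one | Cc1c(O)c(Cc2c(O)c(C)c(O)c3c2OC(C)(C)CC3=O)c(O)c(C(=O)C(C)C)c1O | target

Total step count: 7. Longest linear sequence: 6 (steps 1, 2, 4, 5, 6, 7). Step 3 is the side branch from the common phenol 3.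

Steps most likely to fail

1. Step 6.
- What may go wrong:
  - The palladium enolate may form slowly at a ketone that two ortho substituents twist out of the ring plane.
  - The two chelating ortho-hydroxy ketone units may tie up the catalyst.
  - Palladium metal may precipitate before useful turnover.
  - The ring A side chain may be partly desaturated.
- Fallback: known chemistry, in which α-selenylation and selenoxide syn-elimination replace the catalytic C–H dehydrogenation. It sets out from 12 and rejoins the route at 13.
- With LiN(iPr)2 (3.3 equiv, THF, −78 °C), 12 should give the bis(phenolate) enolate by removal of the less hindered ring B α-CH2 proton.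
- PhSeCl then gives the racemic α-phenylselanyl ketone F1.
- H2O2 with pyridine in CH2Cl2 at 0 °C gives the selenoxide F2.
- Syn-elimination of F2 towards its only β-hydrogen delivers enone 13. A catalytic amount of K2CO3 in MeOH then completes the closure to 14.

2. Step 7.
- What may go wrong:
  - The Lewis acid may ionise the tertiary O1–C2 bond, followed by reclosure through the freed C5 oxygen (Wessely–Moser-type scrambling of the ring C regiochemistry).
  - The HBr generated in the flask may cleave the electron-rich diarylmethane link.
- Fallback: ring closure and ether cleavage are done on the separate halves, and the bridge is made last. It sets out from 7 and 5 and comes back at 15.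
- Ketone 7 under the conditions of step 6 passes through the monomeric enone F3 to 5,7-dimethoxy-2,2,6-trimethylchroman-4-one F4.
- BBr3 converts F4 into 5,7-dihydroxy-2,2,6-trimethylchroman-4-one F5. At this small size F5 can be freed from any regioisomer that scrambling might produce.
- BBr3 converts 5 into 2-methyl-1-(2,4,6-trihydroxy-3-methylphenyl)propan-1-one F6. Formaldehyde 8 with dimethylamine then gives its fully substituted Mannich base F7.
- Warming F7 with F5 in dioxane releases the ortho-quinone methide F8. C8 of F5, the only free ring position in either partner, captures it to give 15.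

3. Step 5.
- What may go wrong:
  - The ortho-quinone methide may condense with itself faster than a hindered, chelated phenolate captures it.
  - Attack through oxygen may persist in place of attack through carbon.
- Fallback: a stronger carbon nucleophile is used and the second acyl group is added after the bridge. It sets out from 10 (made from 9 as in step 5) and 3, and comes back at 12.
- Salt 10 is treated with K2CO3 in the presence of excess non-acylated phenol 3. This should capture 11 quickly and give the mono-ketone diarylmethane F9.
- The unchelated ring B phenol of F9 is esterified selectively with 6 (pyridine, CH2Cl2, 0 °C) to the isovalerate F10.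
- A photo-Fries shift (254 nm, MeCN), for which only the ortho position is open because methyl blocks the para position, moves the acyl group to carbon under neutral conditions and gives 12.

Further compounds
F1 | step 6 | racemic ring B α-phenylselanyl ketone derived from 12 | COc1c(C(=O)C(C)C)c(O)c(Cc2c(O)c(C(=O)C([Se]c3ccccc3)C(C)C)c(OC)c(C)c2OC)c(OC)c1C
F2 | step 6 | selenoxide of F1 (mixture of stereoisomers, eliminates in the flask) | COc1c(C(=O)C(C)C)c(O)c(Cc2c(O)c(C(=O)C([Se](=O)c3ccccc3)C(C)C)c(OC)c(C)c2OC)c(OC)c1C
F3 | step 7 | 1-(6-hydroxy-2,4-dimethoxy-3-methylphenyl)-3-methylbut-2-en-1-one | COc1cc(O)c(C(=O)C=C(C)C)c(OC)c1C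
F4 | step 7 | 5,7-dimethoxy-2,2,6-trimethylchroman-4-one | COc1cc2OC(C)(C)CC(=O)c2c(OC)c1C
F5 | step 7 | 5,7-dihydroxy-2,2,6-trimethylchroman-4-one | Cc1c(O)cc2OC(C)(C)CC(=O)c2c1O
F6 | step 7 | 2-methyl-1-(2,4,6-trihydroxy-3-methylphenyl)propan-1-one | Cc1c(O)cc(O)c(C(=O)C(C)C)c1O
F7 | step 7 | 1-[3-(dimethylaminomethyl)-2,4,6-trihydroxy-5-methylphenyl]-2-methylpropan-1-one | Cc1c(O)c(CN(C)C)c(O)c(C(=O)C(C)C)c1O
F8 | step 7 | 3,5-dihydroxy-4-methyl-6-methylidene-2-(2-methylpropanoyl)cyclohexa-2,4-dien-1-one | C=C1C(=O)C(C(=O)C(C)C)=C(O)C(C)=C1O
F9 | step 5 | 1-[2-hydroxy-3-[(2-hydroxy-4,6-dimethoxy-5-methylphenyl)methyl]-4,6-dimethoxy-5-methylphenyl]-2-methylpropan-1-one | COc1c(C(=O)C(C)C)c(O)c(Cc2c(O)cc(OC)c(C)c2OC)c(OC)c1C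
F10 | step 5 | ring B 3-methylbutanoate ester of F9 | COc1c(C(=O)C(C)C)c(O)c(Cc2c(OC(=O)CC(C)C)cc(OC)c(C)c2OC)c(OC)c1C
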